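Start from the amounts: two charges of X have been run, and the flask lies between them.

| setting | birch | alder | flask |
|---|---|---|---|
| X | 6.5 mM | 26 mM | 13 mM |
| remark | run made earlier | run made earlier |  |
| time |  |  | 1.5 h |

| run | time / min | X / % | G / % | J / % |
|---|---|---|---|---|
| birch | 3.00 | 0.2 | 39.7 | 1.2 |
| birch | 8.00 | 0 | 41.4 | 0.1 |
| birch | 15.0 | 0 | 41.4 | 0.4 |
| birch | 25.0 | 0 | 40.7 | 0 |
| birch | 30.0 | 0 | 40.9 | 0 |
| birch | 40.0 | 0.4 | 41.8 | 0.5 |
| birch | 50.0 | 0.7 | 41.3 | 0.3 |
| alder | 3.00 | 0.6 | 16.9 | 0 |
| alder | 8.00 | 0.6 | 17.4 | 0 |
| alder | 15.0 | 0 | 18.0 | 0.1 |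
| alder | 25.0 | 0 | 17.1 | 0.3 |
| alder | 30.0 | 0 | 18.3 | 0.6 |
| alder | 40.0 | 0 | 18.2 | 0 |
| alder | 50.0 | 0.6 | 17.6 | 0 |

(readings scatter by 0.5 percentage points)

1. at 1.5 h, what has stopped the reaction, if anything has (E counts as not reacted) (all of X has reacted / it is still moving / forward and back rates have come level)
2. part of the X that has turned into other species by 1.5 h (E does not count)
3. the G standing at 1.5 h, as a percentage of the X charged

- what was read earlier has a scatter of 0.5 percentage points, one standard deviation
- in a conversion E counts as not yet reacted
- the reaction counts as stopped when no species that holds the X changes by six tenths of a point or more over the second half of the time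

1. Freeze time first: take the alder reading of X at 3.00 min, which is 0.6% and so stands close to the scatter of 0.5 percentage points, assume a first-order fall, and read a rough time constant of about 0.586 min from it, so expect the flask's 1.5 h to hold about 154 of them.

2. Freeze G next: average each flat run, which gives 41.0% in birch and 17.6% in alder.

3. Treat G's share as the selectivity of a first-order path racing a second-order one, and define the crowding slope, the rise of the reciprocal share per mM of charge: 0.166 mM⁻¹.

4. Walk up that line from birch to the flask's 13 mM, and commit to G at 28.5%.

5. Reforge the weak link, the unseen part: it grows from 59.0% in birch to 82.4% in alder, whereas a plain X ⇌ E balance keeps one ratio of E to X at any charge. So read it as products rather than E, and commit to a conversion near 100 per cent.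

The forecast parts from this reckoning on the stop and the conversion: forward and back rates have come level, with conversion 27% (24.5% to 30%) and G 27% (24.5% to 29.5%), reasoning “That points to a balance rather than complete reaction”.

The flask gives: all of X has reacted, conversion 100%, G 28.0%.

    X ⇌ E (K = 2.13, k = 0.00277 s⁻¹)
    X → J (k = 0.0230 s⁻¹)
    E → D (k = 0.111 s⁻¹)
    2 X → L (k = 3.66 M⁻¹ s⁻¹)
    J → G (k = 0.0269 s⁻¹)
    X + J → Z (k = 3.77 M⁻¹ s⁻¹)

At the start of the flask, X has a half-life of 0.50 min by making J alone but 0.175 min by the step to L alone, which is shorter. At 1.50 h the flask holds, in percent of the X charged, L at 55.2%, G at 28.0% and E at 0%, with G beside the line's 28.5%. For a neighbour flask, the same but charged with 32 mM of X, the crowding slope gives G at 15.0%, and the computed G is 15.1%.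

(The runs come from a simulation on assumed constants.)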